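**Retrosynthetic overview**
- Ring A is bought in acetophenone 1. Ring C is closed first (1 → enaminone 2 → chromone 3), with C2 supplied by DMF-DMA.
- Ring B is bought as arene 4 and activated once as iodide 5. It is attached last.
- Key disconnection: the C2–C1′ bond. Chromone C2 is natively the acceptor β-carbon of the enone. It is converted into a donor, the C2-zinc species 6 (a β-acylvinyl anion, homoenolate-type d3 synthon), and joined to the acceptor carbon of 5 to give Agehoustin B 7.
- The C2–C3–C4 unit is not cut, because its 1,3-oxygen pattern offers no short reversed-polarity bond.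

Assumption: Agehoustin B has no stereocentre, so the SMILES given is the single compound to be made; 1 and 4 are taken as catalogue compounds.

**Route**

Step 1
Reactants: 1 1-(6-hydroxy-2,3,4-trimethoxyphenyl)ethan-1-one
Product: 3 5,6,7-trimethoxy-4H-chromen-4-one, via enaminone 2 (not isolated)
Conditions: DMF-DMA (2.5 equiv), toluene, 100 °C; evaporate; then AcOH, 100 °C
Reagents that add atoms: N,N-dimethylformamide dimethyl acetal (DMF-DMA), COC(OC)N(C)C
Why: Enaminone formation at the acetyl CH3 followed by acid-promoted conjugate addition of the phenol oxygen and loss of dimethylamine (addition–elimination cyclisation) closes ring C; no stereocentre is formed.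

Step 2
Reactants: 4 1,2,3,4-tetramethoxybenzene
Product: 5 1-iodo-2,3,4,5-tetramethoxybenzene
Conditions: NIS (1.05 equiv), TFA (10 mol %), MeCN, 0 °C → rt, dark; Na2S2O3 work-up
Reagents that add atoms: N-iodosuccinimide (NIS), O=C1CCC(=O)N1I
Why: Electrophilic aromatic iodination of a very electron-rich arene whose two free positions are equivalent, so only one mono-iodide can form, and the iodine then hinders and slightly deactivates the last position.

Step 3
Reactants: 3 5,6,7-trimethoxy-4H-chromen-4-one; 5 1-iodo-2,3,4,5-tetramethoxybenzene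
Product: 7 Agehoustin B (5,6,7-trimethoxy-2-(2,3,4,5-tetramethoxyphenyl)-4H-chromen-4-one), via bis(chromen-2-yl)zinc 6 (not isolated)
Conditions: 3 (1.0 equiv), TMP2Zn·2MgCl2·2LiCl (0.55 equiv), THF, −30 °C, 1 h; then 5 (0.85 equiv), Pd(OAc)2 (2 mol %), SPhos (4 mol %), −30 → 50 °C; NH4Cl work-up
Reagents that add atoms: TMP2Zn·2MgCl2·2LiCl, CC1(C)CCCC(C)(C)N1[Zn]N1C(C)(C)CCCC1(C)C.[Mg+2].[Cl-].[Cl-].[Mg+2].[Cl-].[Cl-].[Li+].[Cl-].[Li+].[Cl-] (its zinc is held in 6 only; 7 keeps no reagent atom)
Why: Deprotonative zincation followed by Negishi cross-coupling: the MgCl2 carried by the base binds the C4 carbonyl (helped by 5-OMe), which acidifies the vinylogous C2–H beside the ring oxygen and keeps the amide from being delivered to C3, so zinc enters at C2 and this natively acceptor carbon reacts as a donor with the acceptor carbon of 5; the zinc reagent tolerates the ketone and no stereocentre is formed.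

**Compound list**
1 | 1-(6-hydroxy-2,3,4-trimethoxyphenyl)ethan-1-one | CC(=O)c1c(O)cc(OC)c(OC)c1OC | starting material
2 | (E)-3-(dimethylamino)-1-(6-hydroxy-2,3,4-trimethoxyphenyl)prop-2-en-1-one | CN(C)/C=C/C(=O)c1c(O)cc(OC)c(OC)c1OC | intermediate
3 | 5,6,7-trimethoxy-4H-chromen-4-one | COc1cc2occc(=O)c2c(OC)c1OC | intermediate
4 | 1,2,3,4-tetramethoxybenzene | COc1ccc(OC)c(OC)c1OC | starting material
5 | 1-iodo-2,3,4,5-tetramethoxybenzene | COc1cc(I)c(OC)c(OC)c1OC | intermediate
6 | bis(5,6,7-trimethoxy-4-oxo-4H-chromen-2-yl)zinc | COc1cc2oc([Zn]c3cc(=O)c4c(OC)c(OC)c(OC)cc4o3)cc(=O)c2c(OC)c1OC | intermediate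
7 | Agehoustin B, 5,6,7-trimethoxy-2-(2,3,4,5-tetramethoxyphenyl)-4H-chromen-4-one | COc1cc(-c2cc(=O)c3c(OC)c(OC)c(OC)cc3o2)c(OC)c(OC)c1OC | target

**Count**
Total steps: 3. Longest linear sequence: 2 steps (1 → 3 → 7, or equally 4 → 5 → 7).

**Steps most likely to fail**

1. Step 3 (most likely). The zincation may go to C3 (carbonyl-directed) or to C8–H (flanked by two oxygens) instead of C2. An I2 quench of an aliquot shows the site before the coupling is run. The fallback sets out from 1 and returns at 7, and it keeps the same C2-donor bond formation with C3 blocked. Acetophenone 1 is condensed with DMF-DMA as before, and enaminone 2 is treated in the same flask with NCS (CH2Cl2, 0 °C). This chlorinates the enamine carbon and triggers ring closure to 3-chloro-5,6,7-trimethoxy-4H-chromen-4-one F1. Zincation with TMP2Zn·2MgCl2·2LiCl can then take place only at C2 and gives bis(3-chloro-5,6,7-trimethoxy-4-oxo-4H-chromen-2-yl)zinc F2. F2 is coupled with 5 using Pd(dba)2 and tri(2-furyl)phosphine at 25 °C, a catalyst that leaves the C–Cl bond alone, to give 3-chloro-5,6,7-trimethoxy-2-(2,3,4,5-tetramethoxyphenyl)-4H-chromen-4-one F3. Hydrodechlorination (Pd(OAc)2, XPhos, HCO2Na, DMF, 90 °C) then gives 7.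

2. Step 2. Di-iodination or oxidation of the very electron-rich arene may occur. The fallback sets out from 4 and returns at 5. Ortho-lithiation of 4 (n-BuLi, TMEDA, THF, 0 °C; both free positions are equivalent and ortho to a methoxy group) gives (2,3,4,5-tetramethoxyphenyl)lithium F4. F4 is quenched with I2 at −78 °C to give 5, and one equivalent of base fixes the iodine count at one.

3. Step 1. Condensation at the hindered, hydrogen-bonded acetyl group may be incomplete, or the 5-methoxy group may be lost under hot acid. The fallback sets out from 1 and returns at 3. Claisen formylation of 1 (NaH, HCO2Et, THF, 0 °C → rt) gives, after acidic work-up, the cyclic hemiacetal 2-hydroxy-5,6,7-trimethoxychroman-4-one F5 (racemic; its stereocentre is lost on dehydration). F5 is dehydrated (p-TsOH cat., toluene, reflux) to 3.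

**Further compounds**
F1 | step 3 | 3-chloro-5,6,7-trimethoxy-4H-chromen-4-one | COc1cc2occ(Cl)c(=O)c2c(OC)c1OC
F2 | step 3 | bis(3-chloro-5,6,7-trimethoxy-4-oxo-4H-chromen-2-yl)zinc | COc1cc2oc([Zn]c3oc4cc(OC)c(OC)c(OC)c4c(=O)c3Cl)c(Cl)c(=O)c2c(OC)c1OC
F3 | step 3 | 3-chloro-5,6,7-trimethoxy-2-(2,3,4,5-tetramethoxyphenyl)-4H-chromen-4-one | COc1cc(-c2oc3cc(OC)c(OC)c(OC)c3c(=O)c2Cl)c(OC)c(OC)c1OC
F4 | step 2 | (2,3,4,5-tetramethoxyphenyl)lithium | [Li]c1cc(OC)c(OC)c(OC)c1OC
F5 | step 1 | 2-hydroxy-5,6,7-trimethoxychroman-4-one (racemic hemiacetal) | COc1cc2OC(O)CC(=O)c2c(OC)c1OC
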